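**Plan**

- The retrosynthesis first cuts the thenylic O–C(=O) bond of the 3-methylbut-2-enoate on ring A (the thiophene bearing CH2O); the base-labile enoate goes on last and the oxygen is carried as a TBS ether.
- Ring B (the alkyne-bearing thiophene) carries C≡C–CH2–CH2–O–C(=O)CH2CH(CH3)2: an acetylide carbon joined to the two carbons and the oxygen of an opened oxirane, the oxygen capped by an acyl chloride. The C(sp)–CH2 bond and the ester O–C(=O) bond are therefore cut together.
- The ethynyl group goes back to an aldehyde (one-carbon homologation), and the aldehyde to the free α-C–H of ring B.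
- Forward, from 2,2'-bithiophene-5-carbaldehyde: reduce, silylate, formylate ring B, homologate to the alkyne, assemble the chain in one flask, desilylate, acylate. Both rings are bought and none is formed.
- The target has no stereocentre, and its only alkene carries two identical methyl groups, so there is no stereochemistry to set.

Key step: step 5

Remark: ring A is the thiophene bearing the oxymethyl group and ring B the other one throughout. Primed and unprimed locants follow nomenclature rules and may swap between compounds. Oxirane is taken as a commercial THF solution.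

**Route**

Step 1
Reactants: 1 2,2'-bithiophene-5-carbaldehyde
Product: 2 (2,2'-bithiophen-5-yl)methanol
Conditions: NaBH4, MeOH/THF, 0 °C
Reagents that add atoms: none
Why: Borohydride reduction of an aryl aldehyde to the primary alcohol is chemoselective and leaves both thiophene rings untouched.

Step 2
Reactants: 2 (2,2'-bithiophen-5-yl)methanol
Product: 3 tert-butyl[(2,2'-bithiophen-5-yl)methoxy]dimethylsilane
Conditions: TBSCl, imidazole, DMF, rt
Reagents that add atoms: tert-butyldimethylsilyl chloride, CC(C)(C)[Si](C)(C)Cl
Why: Imidazole-promoted silylation of a primary alcohol gives a silyl ether that should withstand the organolithium and carbonate/methanol steps ahead and can later be removed by fluoride without harm to an ester.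

Step 3
Reactants: 3 tert-butyl[(2,2'-bithiophen-5-yl)methoxy]dimethylsilane
Product: 5 5'-(tert-butyldimethylsilyloxymethyl)-2,2'-bithiophene-5-carbaldehyde, via 5'-lithio silyl ether 4 (not isolated)
Conditions: n-BuLi, THF, −78 °C; DMF, −78 → 0 °C; H2O
Reagents that add atoms: N,N-dimethylformamide, CN(C)C=O
Why: α-Lithiation of thiophene by n-BuLi should take place at the only free α-position (ring B), and the aryllithium is formylated by DMF in a Bouveault aldehyde synthesis.

Step 4
Reactants: 5 5'-(tert-butyldimethylsilyloxymethyl)-2,2'-bithiophene-5-carbaldehyde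
Product: 6 tert-butyl[(5'-ethynyl-2,2'-bithiophen-5-yl)methoxy]dimethylsilane
Conditions: dimethyl (1-diazo-2-oxopropyl)phosphonate, K2CO3, MeOH/THF, 0 °C → rt
Reagents that add atoms: dimethyl (1-diazo-2-oxopropyl)phosphonate, COP(=O)(OC)C(=[N+]=[N-])C(C)=O
Why: Seyferth–Gilbert homologation in its Ohira–Bestmann form turns a non-enolisable aryl aldehyde into the terminal alkyne under carbonate/methanol conditions that a primary TBS ether tolerates.

Step 5
Reactants: 6 tert-butyl[(5'-ethynyl-2,2'-bithiophen-5-yl)methoxy]dimethylsilane; 7 oxirane; 8 3-methylbutanoyl chloride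
Product: 11 4-[5'-(tert-butyldimethylsilyloxymethyl)-2,2'-bithiophen-5-yl]but-3-yn-1-yl 3-methylbutanoate, via lithium acetylide 9 (not isolated), via lithium but-3-yn-1-olate 10 (not isolated)
Conditions: n-BuLi (1.0 equiv), THF, −78 °C; DMPU, 7 (2 equiv), −78 °C → rt; Ar purge; 8 (1.3 equiv), 0 °C → rt
Reagents that add atoms: none
Why: n-BuLi deprotonates the terminal alkyne of 6 to give lithium acetylide 9, whose sp carbon attacks a CH2 of oxirane in an SN2 opening driven by ring strain and helped by DMPU, which breaks up the acetylide aggregates; this forms the C(sp)–CH2 bond and leaves lithium alkoxide 10. Compound 10 is then the only strong nucleophile in the flask and undergoes nucleophilic acyl substitution with 3-methylbutanoyl chloride, forming the ester C–O bond and LiCl. The closest known reaction type is the opening of epoxides by lithium acetylides in a dipolar aprotic cosolvent with capture of the alkoxide by an acyl halide in the same flask. No ring is closed and no stereocentre is created, and because oxirane is symmetrical the site of opening is not in question. The step needs deprotonation at the alkyne alone and a single oxirane insertion: every thiophene α-position of 6 is substituted, the alkyne C–H is by far the most acidic site, n-BuLi is held at one equivalent so that none is left to attack the acyl chloride, and surplus oxirane is swept out before acylation. The silyl ether on ring A is inert to all three reagents, which is why it takes the place of the enoate ester at this stage.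

Step 6
Reactants: 11 4-[5'-(tert-butyldimethylsilyloxymethyl)-2,2'-bithiophen-5-yl]but-3-yn-1-yl 3-methylbutanoate
Product: 12 4-[5'-(hydroxymethyl)-2,2'-bithiophen-5-yl]but-3-yn-1-yl 3-methylbutanoate
Conditions: TBAF, AcOH (1:1), THF, 0 °C → rt
Reagents that add atoms: none
Why: Fluoride-induced cleavage of the Si–O bond (desilylation) frees the primary alcohol, and the acetic acid buffer should keep the medium from becoming basic enough to cleave or transfer the isovalerate ester.

Step 7
Reactants: 12 4-[5'-(hydroxymethyl)-2,2'-bithiophen-5-yl]but-3-yn-1-yl 3-methylbutanoate; 13 3-methylbut-2-enoyl chloride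
Product: 14 {5'-[4-(3-methylbutanoyloxy)but-1-yn-1-yl]-2,2'-bithiophen-5-yl}methyl 3-methylbut-2-enoate
Conditions: 13, pyridine, DMAP (cat.), CH2Cl2, 0 °C
Reagents that add atoms: none
Why: O-Acylation of a primary alcohol by an acyl chloride (nucleophilic acyl substitution) with pyridine as a mild HCl scavenger should give the conjugated ester, since pyridine is too weak a base to drive the acyl chloride to a vinylketene.

**Compound list**

1 | 2,2'-bithiophene-5-carbaldehyde | O=Cc1ccc(-c2cccs2)s1 | starting material
2 | (2,2'-bithiophen-5-yl)methanol | OCc1ccc(-c2cccs2)s1 | intermediate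
3 | tert-butyl[(2,2'-bithiophen-5-yl)methoxy]dimethylsilane | CC(C)(C)[Si](C)(C)OCc1ccc(-c2cccs2)s1 | intermediate
4 | tert-butyl[(5'-lithio-2,2'-bithiophen-5-yl)methoxy]dimethylsilane (not isolated) | [Li]c1ccc(-c2ccc(CO[Si](C)(C)C(C)(C)C)s2)s1 | intermediate
5 | 5'-(tert-butyldimethylsilyloxymethyl)-2,2'-bithiophene-5-carbaldehyde | O=Cc1ccc(-c2ccc(CO[Si](C)(C)C(C)(C)C)s2)s1 | intermediate
6 | tert-butyl[(5'-ethynyl-2,2'-bithiophen-5-yl)methoxy]dimethylsilane | C#Cc1ccc(-c2ccc(CO[Si](C)(C)C(C)(C)C)s2)s1 | intermediate
7 | oxirane | C1CO1 | starting material
8 | 3-methylbutanoyl chloride | CC(C)CC(=O)Cl | starting material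
9 | lithium acetylide of 6, {[5'-(tert-butyldimethylsilyloxymethyl)-2,2'-bithiophen-5-yl]ethynyl}lithium (not isolated) | [Li]C#Cc1ccc(-c2ccc(CO[Si](C)(C)C(C)(C)C)s2)s1 | intermediate
10 | lithium 4-[5'-(tert-butyldimethylsilyloxymethyl)-2,2'-bithiophen-5-yl]but-3-yn-1-olate (not isolated) | [Li]OCCC#Cc1ccc(-c2ccc(CO[Si](C)(C)C(C)(C)C)s2)s1 | intermediate
11 | 4-[5'-(tert-butyldimethylsilyloxymethyl)-2,2'-bithiophen-5-yl]but-3-yn-1-yl 3-methylbutanoate | CC(C)CC(=O)OCCC#Cc1ccc(-c2ccc(CO[Si](C)(C)C(C)(C)C)s2)s1 | intermediate
12 | 4-[5'-(hydroxymethyl)-2,2'-bithiophen-5-yl]but-3-yn-1-yl 3-methylbutanoate | CC(C)CC(=O)OCCC#Cc1ccc(-c2ccc(CO)s2)s1 | intermediate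
13 | 3-methylbut-2-enoyl chloride | CC(C)=CC(=O)Cl | starting material
14 | {5'-[4-(3-methylbutanoyloxy)but-1-yn-1-yl]-2,2'-bithiophen-5-yl}methyl 3-methylbut-2-enoate (CNP0114739.0) | CC(C)=CC(=O)OCc1ccc(-c2ccc(C#CCCOC(=O)CC(C)C)s2)s1 | target

**Count**

Total steps: 7. Longest linear sequence: 7 steps (1 → 14).

**Steps most likely to fail, with fallbacks**

Step 5. The conjugated arylacetylide may open oxirane sluggishly. Unreacted acetylide would then be acylated at carbon to an ynone, and leftover oxirane could use up acyl chloride. The fallback drops the oxirane opening and joins the complete side chain by cross-coupling. It sets out from compound 3, which is lithiated to 4 as in step 3 and quenched with I2 (THF, −78 °C) to give tert-butyl[(5'-iodo-2,2'-bithiophen-5-yl)methoxy]dimethylsilane F1. Separately, commercial but-3-yn-1-ol is acylated with compound 8 (pyridine, CH2Cl2, 0 °C) to give but-3-yn-1-yl 3-methylbutanoate F2. Sonogashira coupling of F1 with F2 (Pd(PPh3)2Cl2, copper monoiodide CuI, Et3N, THF, rt) should form the C(sp)–C(thienyl) bond and comes back to the route at compound 11.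

Step 7. The acyl chloride may lose a γ-proton to base and pass through a vinylketene, which would deliver the deconjugated 3-methylbut-3-enoate. The thenylic alcohol may also ionise under the HCl released. The fallback activates the alcohol instead of the acid: from compound 12, a Mitsunobu esterification with 3-methylbut-2-enoic acid (PPh3, diisopropyl azodicarboxylate, THF, 0 °C) under neutral conditions leads straight to compound 14. No new compound arises on the way.

Step 3. Deprotonation may stray to the thenylic CH2 next to the silyloxy group, followed by silyl migration, or ring lithiation may be incomplete. The fallback replaces deprotonation, formylation and homologation by electrophilic halogenation and cross-coupling. It sets out from compound 3, which is brominated at the free α-position of ring B with N-bromosuccinimide (DMF, 0 °C, dark) to give [(5'-bromo-2,2'-bithiophen-5-yl)methoxy](tert-butyl)dimethylsilane F3. Sonogashira coupling with ethynyltrimethylsilane (Pd(PPh3)2Cl2, copper monoiodide CuI, Et3N, THF, 60 °C) gives tert-butyldimethyl{[5'-(trimethylsilylethynyl)-2,2'-bithiophen-5-yl]methoxy}silane F4. Selective C–Si cleavage with K2CO3 in MeOH then comes back to the route at compound 6, so that step 4 is bypassed as well.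

**Further compounds**

F1 | step 5 | tert-butyl[(5'-iodo-2,2'-bithiophen-5-yl)methoxy]dimethylsilane | Ic1ccc(-c2ccc(CO[Si](C)(C)C(C)(C)C)s2)s1
F2 | step 5 | but-3-yn-1-yl 3-methylbutanoate | C#CCCOC(=O)CC(C)C
F0 | step 7 | none | none
F3 | step 3 | [(5'-bromo-2,2'-bithiophen-5-yl)methoxy](tert-butyl)dimethylsilane | Brc1ccc(-c2ccc(CO[Si](C)(C)C(C)(C)C)s2)s1
F4 | step 3 | tert-butyldimethyl{[5'-(trimethylsilylethynyl)-2,2'-bithiophen-5-yl]methoxy}silane | C[Si](C)(C)C#Cc1ccc(-c2ccc(CO[Si](C)(C)C(C)(C)C)s2)s1
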